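## Structural features

The target is built on ring A, a cyclohex-2-en-1-one (C1 ketone, C2 bearing the amide nitrogen, C3 olefinic CH, C4 tertiary carbinol) that is cis-fused across C5–C6 to ring B, an oxirane. Two chains leave ring A: at C2 the nitrogen of a (2E,4R)-2,4-dimethyloct-2-enamide, and at C4 an all-E hepta-1,3,5-trienamide whose nitrogen sits on ring C, a 2-amino-3-hydroxycyclopent-2-enone. The three ring stereocentres C4 (S), C5 (R) and C6 (S) are contiguous, with the C4 hydroxyl on the same face as the oxirane oxygen. The fourth stereocentre, C4 of the octenoyl chain (R), is isolated and allylic. Fragile groups are the α,β-epoxy ketone (bases, nucleophiles, reductants), the doubly allylic tertiary carbinol (acid), the triene (light, acid), the acidic enol of ring C, and any α-branched aldehyde used to make the upper chain (epimerisation). The real difficulty is ring A: five of its six carbons carry a heteroatom, it sits at the oxidation level of an aminoquinone so most intermediates can aromatise, its three adjacent centres must be set absolutely, and nitrogen must go to C2 and not C3. The key step uses the fact that C1 and C6 carry neighbouring oxygens ortho and meta to the heteroatom-bearing sp2 carbon C2. This is the pattern toluene dioxygenase imposes on a monosubstituted benzene, so a bromine at C2 lets the enzyme set C6 and mark C2 in one operation.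

## Logic of the disconnections

34 ⇒ 33 + 17. The bond cut is the sp2–sp2 single bond between the second and third carbons of the trienamide chain, counted from C4. This puts the triene and the acidic ring C into the last step, splits the molecule into two halves of similar size, and keeps each alkene geometry defined inside a fragment. The forward step must be a neutral, stereoretentive coupling that tolerates a free tertiary alcohol, an epoxy ketone and an enol.

33 ⇒ 32 ⇒ 31. The C–Sn bond and then the terminal alkyne C–H are taken back, the latter to a C–Si bond. The silylalkyne is the only form of the two-carbon handle that is inert to the copper chemistry of the preceding stage. The forward steps need a buffered desilylation and a syn hydrostannation that puts tin on the terminal carbon without reducing the enone or the oxirane.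

31 ⇒ 30 + 9. The C2–N bond is cut. C2 is the carbon that carries bromine from the first step of the ring synthesis, and the complete upper chain with its stereocentre arrives in one piece. The forward step is a C–N coupling on an α-bromo enone, with a base mild enough for the epoxy ketone.

30 ⇒ 29 ⇒ 26 + 27 (through 28). The C1 carbonyl is taken back to the carbinol, then the C4–C(sp) bond is cut. With C1 at the alcohol level, C4 is the only carbonyl, and the neighbouring oxirane sends the nucleophile to the opposite face, which creates the C4 centre. The forward step needs carbonyl rather than conjugate addition to a β-bromo enone, and a masked C1 hydroxyl.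

26 ⇒ 25 ⇒ 23 (through 24). The O–Si bond is cut, then the C5–O bond of the oxirane, back to a C5 bromide trans to the C6 oxygen; the C1/C6 diol is returned to its acetal. Closing from the C6 oxygen keeps the enzymatic configuration at C6 and sets C5 by inversion. The leaving group must be anti to C6–O, and C4 must be a ketone, both to activate C5 and so that no C4 hydroxyl competes.

23 ⇒ 22 ⇒ 21. The C4 carbonyl goes back to the carbinol, then the C4–O and C5–Br bonds are cut together. One anti addition across the only electron-rich alkene supplies oxygen at C4 and a leaving group at C5 on the face opposite the acetal; this does the work of an epoxidation, an opening and a sulfonylation. The forward step must attack the unbrominated alkene from the face anti to the dioxolane, with water entering at the allylic carbon.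

21 ⇒ 20 ⇒ 18 + 19. After removal of the acetal, the C1–O and C6–O bonds are cut together and the arene is restored. All six ring carbons and the C2 marker then come from a commodity arene, and two stereocentres come from an achiral substrate. The forward step is an enantio- and regioselective cis-dihydroxylation of an arene, which only the enzyme offers.

9 ⇒ 8 ⇒ 5 + 6 (through 7) ⇒ 4 ⇒ 3 ⇒ 1 + 2. The amide C–N bond, the C2=C3 alkene of the octenoyl chain and the bond from the chain stereocentre to its methyl group are cut in turn. This reduces the chain to a six-carbon acyl unit on a recoverable auxiliary. The forward steps need an E-selective olefination that does not epimerise the α-branched aldehyde, and an auxiliary-controlled methylation.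

17 ⇒ 15 + 12; 15 ⇒ 14 ⇒ 13; 12 ⇒ 11 ⇒ 10. The amide C–N bond is cut, the acid is taken back through the aldehyde to a five-carbon dienolate salt, and the C–N bond of ring C is taken back to the dione. The forward steps need N- over O-acylation and retention of the (2E,4E) geometry.

## Other disconnections considered

Alternative 1: The cut removes the four ring C–O bonds at C3, C4, C5 and C6 together and leads back to the diene A1, which carries the alkynyl group on C4 and a silyloxy stereocentre on C1. In the forward sense A1 would add singlet oxygen (porphyrin sensitiser, light) across C3 and C6 on the face away from the silyloxy group to give endoperoxide A2. Co(TPP), a divalent cobalt porphyrin, would then isomerise A2 in the same flask to the syn bis-epoxide A3.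
- In favour: one molecule of oxidant supplies both the oxirane oxygen and the future C4 carbinol oxygen. Their syn relation follows from the mechanism. The C4 carbon substituent is already present, so no face-selective carbonyl addition is needed. Oxidation at C1 would later open the C3–C4 oxirane by β-elimination to the enone, converging on the epoxyquinol A7.
- Against: the absolute configuration rests on a single silyloxy centre that has to be made enantiopure separately and is destroyed afterwards. Facial control by that remote group is substrate-dependent. A1 is one elimination of silanol away from an arene. C2 is a bare methylene, so nitrogen needs an extra α-halogenation before the same copper amidation.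
- Comparison: on ring oxygenation this alternative is the better plan (four C–O bonds in one flask against steps 13–15). The syn relation is equally secure in both. The chosen plan is stronger on the source of absolute configuration and on the C2 handle. Overall step counts should be similar once the preparation of A1 and the halogenation are counted.

Alternative 2: The cut is a ring contraction: the C4–C5 ring bond and the ester carbon on C4 are traced back to the seven-membered triketone A4. In the forward sense methoxide would add to one carbonyl of the vicinal dione of A4, and the ring carbon on that carbonyl would migrate to the neighbouring carbonyl carbon (benzilic ester rearrangement), giving the quinol ester A5.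
- In favour: the quaternary carbinol C4 and the first carbon of the lower chain are made together without an organometallic reagent. The ester is a handle for chain extension by olefination, which would avoid organotin chemistry; on that point it is better than the chosen plan.
- Against: A4 is not a commercial compound and needs several steps itself. A5 is achiral, so no stereocentre is set and an enantioselective epoxidation is still required. The ester makes the dienone prone to acyl migration and aromatisation, and must be reduced next to a cross-conjugated dienone. C2 still lacks nitrogen.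
- Comparison: structurally it addresses only C4 and its carbon substituent. The anionic 1,2-shift is sound but competes with conjugate addition of methoxide. In step economy it is clearly longer than the chosen plan.

Alternative 3: The cut is the pair of C–O bonds of the oxirane at C5 and C6, leading back to the achiral quinol A6, which should be available in two operations from 27. In the forward sense the sodium alkoxide of A6 would deliver a trityl peroxide oxygen, in the presence of one enantiomer of diisopropyl tartrate, to one enone arm on the face of the C4 oxygen, giving the epoxyquinol A7.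
- In favour: C4, C5 and C6 are set in one step from an achiral precursor. The syn relation is enforced by delivery from the C4 alkoxide. No fermentation is needed. To the epoxyquinol stage it is shorter than the chosen plan (about three steps against eight) and equal in control of relative configuration.
- Against: the enantioselectivity is reagent-controlled by a stoichiometric additive, and its level for an alkynyl quinol is uncertain, whereas the enzyme is expected to give one enantiomer. A7 has no substituent at C2, so an α-halogenation has to precede amidation.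
- Comparison: this is the closest competitor and converges with the chosen route after halogenation. The chosen plan is preferred for its absolute stereocontrol and the built-in C2 bromine. Alternative 3 is kept as the fallback for the key step.

Key step: step 11

Remarks on the chemistry:
- Ring positions C1–C6 in the Why lines follow ring A of the target (C1 ketone, C2 nitrogen-bearing, C3, C4 carbinol, C5 and C6 oxirane); systematic names use their own locants.
- The configurations were re-derived: the dihydrodiol is (1S,2S) and cis, and its oxygen at the carbon meta to bromine maps onto the C6 oxirane oxygen of the (4S,5R,6S) ring without change of sense. No structure needed correcting; descriptors at some ring carbons change along the route only because substituent priorities change.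
- Compounds 1, 6, 13 and 27 are taken to be commercial.

## Route

Step 1
Reactants: 1 (4R)-4-benzyl-1,3-oxazolidin-2-one; 2 hexanoyl chloride
Product: 3 (4R)-4-benzyl-3-hexanoyl-1,3-oxazolidin-2-one
Conditions: n-BuLi, THF, −78 °C; then 2, −78 → 0 °C
Reagents that add atoms: none
Why: N-Acylation of the lithiated auxiliary by the acid chloride; no new stereocentre is formed.

Step 2
Reactants: 3
Product: 4 (4R)-4-benzyl-3-[(2R)-2-methylhexanoyl]-1,3-oxazolidin-2-one
Conditions: NaN(SiMe3)2, THF, −78 °C; MeI, −78 → −40 °C
Reagents that add atoms: iodomethane, CI
Why: Evans alkylation: the chelated Z-sodium enolate is methylated on the face opposite the benzyl group, which with the (R)-auxiliary should give the (2R) centre, the future C4 of the octenoyl chain.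

Step 3
Reactants: 4
Product: 5 (2R)-2-methylhexan-1-ol
Conditions: LiBH4, H2O (1 equiv), Et2O, 0 °C
Reagents that add atoms: none
Why: Hydride reduction of the exocyclic imide carbonyl releases the primary alcohol and the intact auxiliary; the α-stereocentre is not enolised under these conditions.

Step 4
Reactants: 5; 6 ethyl 2-(triphenyl-λ5-phosphanylidene)propanoate
Product: 8 ethyl (2E,4R)-2,4-dimethyloct-2-enoate, via (2R)-2-methylhexanal 7 (not isolated)
Conditions: Dess–Martin periodinane, CH2Cl2, 0 °C → rt; then 6, 40 °C
Reagents that add atoms: none
Why: Dess–Martin oxidation followed in the same flask by Wittig olefination with a stabilised α-methyl ylide, which should give the (E)-trisubstituted alkene; not isolating 7 limits epimerisation of its α-centre.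

Step 5
Reactants: 8
Product: 9 (2E,4R)-2,4-dimethyloct-2-enamide
Conditions: Me3Al, NH4Cl, toluene, 0 → 50 °C
Reagents that add atoms: ammonium chloride, [NH4+].[Cl-]
Why: Aluminium amide aminolysis of the ester (Weinreb type): MeAl(Cl)NH2 formed in the flask transfers NH2 to the carbonyl; alkene geometry and the γ-stereocentre are not touched.

Step 6
Reactants: 10 cyclopentane-1,3-dione
Product: 11 3-hydroxy-2-nitrocyclopent-2-en-1-one
Conditions: fuming HNO3, Et2O, 0 °C
Reagents that add atoms: nitric acid, O[N+](=O)[O-]
Why: Electrophilic nitration of the enol of a cyclic 1,3-dione at its nucleophilic C2.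

Step 7
Reactants: 11
Product: 12 2-amino-3-hydroxycyclopent-2-en-1-one hydrochloride
Conditions: H2 (1 atm), Pd/C, HCl, EtOH, rt
Reagents that add atoms: hydrogen chloride, Cl
Why: Catalytic hydrogenation of the nitro group; the amine is trapped as its hydrochloride so that the electron-rich aminoenolone neither oxidises nor self-condenses.

Step 8
Reactants: 13 potassium (1E,3E)-5-oxopenta-1,3-dien-1-olate (glutaconaldehyde potassium salt)
Product: 14 (2E,4E)-5-bromopenta-2,4-dienal
Conditions: PPh3, Br2, CH2Cl2, 0 °C; then 13, 0 °C → rt
Reagents that add atoms: bromine, BrBr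
Why: The dienolate oxygen is activated as an oxyphosphonium ion by Ph3PBr2 and replaced by bromide through addition–elimination; the conjugated product should settle as the (2E,4E) isomer.

Step 9
Reactants: 14
Product: 15 (2E,4E)-5-bromopenta-2,4-dienoic acid
Conditions: NaClO2, NaH2PO4, 2-methylbut-2-ene, t-BuOH/H2O, 0 °C → rt
Reagents that add atoms: sodium chlorite, [Na+].[O-]Cl=O
Why: Pinnick oxidation of the aldehyde with a hypochlorite scavenger; the bromodiene and its geometry are inert to these conditions.

Step 10
Reactants: 15; 12
Product: 17 (2E,4E)-5-bromo-N-(2-hydroxy-5-oxocyclopent-1-en-1-yl)penta-2,4-dienamide, via (2E,4E)-5-bromopenta-2,4-dienoyl chloride 16 (not isolated)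
Conditions: (COCl)2, DMF (cat.), CH2Cl2, 0 °C → rt; evaporate; then 12, Et3N, THF/DMF, 0 °C → rt
Reagents that add atoms: none
Why: Acid chloride formation and N-acylation of the aminoenolone; any enol ester formed first is expected to pass its acyl group to nitrogen, giving the hydrogen-bonded enol amide.

Step 11
Reactants: 18 bromobenzene; 19 dioxygen
Product: 20 (1S,2S)-3-bromocyclohexa-3,5-diene-1,2-diol
Conditions: E. coli JM109(pDTG601) whole cells (toluene dioxygenase, IPTG-induced), glucose feed, air, mineral-salts medium, pH 6.8–7.0, 30–35 °C; EtOAc extraction, cold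
Reagents that add atoms: none
Why: Toluene dioxygenase is a Rieske non-heme iron dioxygenase: electrons from NADH, regenerated from glucose by the cells, reach the mononuclear iron site, where 19 is activated and both of its oxygen atoms are delivered to the same face of one π bond of 18, so the C1–O and C6–O bonds form cis and the arene is dearomatised without any ring closure. This is the established reaction type for the enzyme, cis-dihydroxylation of a monosubstituted benzene at its ortho and meta carbons, and halobenzenes are standard substrates. Both new stereocentres are set by the chiral active site alone, since the substrate has no stereo-element, which should give the (1S,2S) diol as one enantiomer. The step needs regioselectivity (ortho/meta rather than meta/para oxidation) and enantioface selectivity; both follow from the way the binding pocket orients the ring by its bromine, the only feature that distinguishes the ring positions. Over-oxidation is avoided because the recombinant host lacks the diol dehydrogenase, and loss of water back to a phenol is held off by keeping broth and extract neutral and cold. Bromine ends on the sp2 carbon that becomes C2, and the oxygen on the meta carbon already has the configuration of the C6 oxirane oxygen.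

Step 12
Reactants: 20
Product: 21 (3aS,7aS)-4-bromo-2,2-dimethyl-3a,7a-dihydro-1,3-benzodioxole
Conditions: 2,2-dimethoxypropane, TsOH·H2O (cat.), acetone, 0 °C → rt
Reagents that add atoms: 2,2-dimethoxypropane, COC(C)(C)OC
Why: Acetal exchange on the cis-diol stops acid-catalysed dehydration to a phenol and shields one face of the diene; the product is used at once because such dienes dimerise slowly by cycloaddition.

Step 13
Reactants: 21
Product: 22 (3aR,4R,5S,7aS)-4,7-dibromo-2,2-dimethyl-3a,4,5,7a-tetrahydro-1,3-benzodioxol-5-ol
Conditions: NBS, THF/H2O (4:1), 0 °C, dark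
Reagents that add atoms: N-bromosuccinimide, O=C1CCC(=O)N1Br; water, O
Why: Bromohydrin formation: the bromonium ion forms on the more electron-rich, unbrominated alkene on the face opposite the dioxolane, and water opens it anti at the allylic carbon C4, so the C5 bromide ends trans to the C6 oxygen.

Step 14
Reactants: 22
Product: 23 (3aR,4S,7aS)-4,7-dibromo-2,2-dimethyl-3a,7a-dihydro-1,3-benzodioxol-5(4H)-one
Conditions: Dess–Martin periodinane, CH2Cl2, 0 °C → rt
Reagents that add atoms: none
Why: Dess–Martin oxidation of the only free, allylic hydroxyl; the C4 ketone removes the one competing nucleophile for the later closure and activates the C5 bromide, and the near-neutral medium should not epimerise the α-bromo centre.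

Step 15
Reactants: 23
Product: 25 (1R,5S,6R)-4-bromo-5-hydroxy-7-oxabicyclo[4.1.0]hept-3-en-2-one, via (4S,5R,6S)-3,6-dibromo-4,5-dihydroxycyclohex-2-en-1-one 24 (not isolated)
Conditions: TFA/H2O (9:1), 0 °C; evaporate (toluene); then K2CO3, MeCN, 0 °C → rt
Reagents that add atoms: none
Why: Acid hydrolysis of the acetal frees the C1 and C6 hydroxyls, and mild base then lets the C6 oxygen displace the trans α-keto bromide at C5 (intramolecular SN2, 3-exo-tet) with inversion at C5; the oxirane therefore lies on the face of the enzymatically installed C6 oxygen, and the C1 hydroxyl is too remote to compete.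

Step 16
Reactants: 25
Product: 26 (1R,5S,6S)-4-bromo-5-[(trimethylsilyl)oxy]-7-oxabicyclo[4.1.0]hept-3-en-2-one
Conditions: TMSOTf, 2,6-lutidine, CH2Cl2, −78 °C
Reagents that add atoms: trimethylsilyl trifluoromethanesulfonate, C[Si](C)(C)OS(=O)(=O)C(F)(F)F
Why: Silylation of the secondary alcohol with a silyl triflate and a hindered base that does not add to the β-bromo enone; the temporary ether keeps the C1 oxygen from consuming or misdirecting the acetylide.

Step 17
Reactants: 26; 27 (triisopropylsilyl)acetylene
Product: 29 (1R,2R,5S,6R)-4-bromo-2-[(triisopropylsilyl)ethynyl]-7-oxabicyclo[4.1.0]hept-3-ene-2,5-diol, via trimethylsilyl ether adduct 28 (not isolated)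
Conditions: 27, n-BuLi, THF, −78 °C; then 26, −78 °C; aq. NH4Cl; then citric acid, MeOH, rt
Reagents that add atoms: none
Why: 1,2-Addition of the lithium acetylide to the C4 carbonyl from the face opposite the adjacent oxirane oxygen (the usual bias of α,β-epoxy ketones, reinforced by the silyloxy group on the same face) places the new C4 hydroxyl syn to the oxirane; hard acetylides favour carbonyl over conjugate addition, and mild acidic methanolysis removes the trimethylsilyl ether.

Step 18
Reactants: 29
Product: 30 (1S,5R,6R)-3-bromo-5-hydroxy-5-[(triisopropylsilyl)ethynyl]-7-oxabicyclo[4.1.0]hept-3-en-2-one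
Conditions: Dess–Martin periodinane, NaHCO3, CH2Cl2, 0 °C → rt
Reagents that add atoms: none
Why: Dess–Martin oxidation of the secondary allylic alcohol to the α-bromo enone; the tertiary carbinol cannot be oxidised and the buffered medium spares the oxirane and the silylalkyne.

Step 19
Reactants: 30; 9
Product: 31 (2E,4R)-N-[(1S,5R,6R)-5-hydroxy-2-oxo-5-[(triisopropylsilyl)ethynyl]-7-oxabicyclo[4.1.0]hept-3-en-3-yl]-2,4-dimethyloct-2-enamide
Conditions: CuI (10 mol %), MeNHCH2CH2NHMe (20 mol %), K2CO3, toluene, 60–70 °C
Reagents that add atoms: none
Why: Goldberg–Buchwald vinylic amidation: the monovalent copper amidate held by the diamine inserts into the activated C2–Br bond, and reductive elimination forms C2–N without moving the double bond; the ring stereocentres are not involved.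

Step 20
Reactants: 31
Product: 32 (2E,4R)-N-[(1S,5R,6R)-5-ethynyl-5-hydroxy-2-oxo-7-oxabicyclo[4.1.0]hept-3-en-3-yl]-2,4-dimethyloct-2-enamide
Conditions: Bu4NF, AcOH, THF, 0 °C
Reagents that add atoms: none
Why: Fluoride cleaves the C(sp)–Si bond; acetic acid buffers the medium so that the epoxy ketone and the tertiary alkoxide are not exposed to strong base.

Step 21
Reactants: 32
Product: 33 (2E,4R)-N-[(1S,5R,6R)-5-hydroxy-2-oxo-5-[(E)-2-(tributylstannyl)ethenyl]-7-oxabicyclo[4.1.0]hept-3-en-3-yl]-2,4-dimethyloct-2-enamide
Conditions: Bu3SnH (slow addition), PdCl2(PPh3)2 (3 mol %), THF, 0 °C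
Reagents that add atoms: tributyltin hydride, CCCC[SnH](CCCC)CCCC
Why: Palladium-catalysed hydrostannation (zerovalent palladium formed in the flask) adds Sn–H syn across the terminal alkyne, with tin on the terminal carbon away from the fully substituted carbinol, giving the (E)-stannane; slow addition keeps the hydride concentration low so the alkyne reacts before the enone.

Step 22
Reactants: 33; 17
Product: 34 (2E,4R)-N-[(1S,5S,6R)-5-hydroxy-5-[(1E,3E,5E)-7-[(2-hydroxy-5-oxocyclopent-1-en-1-yl)amino]-7-oxohepta-1,3,5-trien-1-yl]-2-oxo-7-oxabicyclo[4.1.0]hept-3-en-3-yl]-2,4-dimethyloct-2-enamide (CNP0259711.1)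
Conditions: PdCl2(MeCN)2 (5 mol %), DMF, rt, dark
Reagents that add atoms: none
Why: Stille coupling: oxidative addition of the dienyl bromide to zerovalent palladium, transmetalation and reductive elimination all proceed with retention, so the (E)-stannane and the (2E,4E)-bromide should give the all-E triene under neutral conditions that tolerate the free hydroxyl, enol and epoxy ketone.

## Compound list

1 | (4R)-4-benzyl-1,3-oxazolidin-2-one | O=C1N[C@H](Cc2ccccc2)CO1 | starting material
2 | hexanoyl chloride | CCCCCC(Cl)=O | starting material
3 | (4R)-4-benzyl-3-hexanoyl-1,3-oxazolidin-2-one | CCCCCC(=O)N1[C@H](Cc2ccccc2)COC1=O | intermediate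
4 | (4R)-4-benzyl-3-[(2R)-2-methylhexanoyl]-1,3-oxazolidin-2-one | CCCC[C@@H](C)C(=O)N1[C@H](Cc2ccccc2)COC1=O | intermediate
5 | (2R)-2-methylhexan-1-ol | CCCC[C@@H](C)CO | intermediate
6 | ethyl 2-(triphenyl-λ5-phosphanylidene)propanoate | CCOC(=O)C(C)=P(c1ccccc1)(c1ccccc1)c1ccccc1 | starting material
7 | (2R)-2-methylhexanal | CCCC[C@@H](C)C=O | intermediate
8 | ethyl (2E,4R)-2,4-dimethyloct-2-enoate | CCCC[C@@H](C)/C=C(\C)C(=O)OCC | intermediate
9 | (2E,4R)-2,4-dimethyloct-2-enamide | CCCC[C@@H](C)/C=C(\C)C(N)=O | intermediate
10 | cyclopentane-1,3-dione | O=C1CCC(=O)C1 | starting material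
11 | 3-hydroxy-2-nitrocyclopent-2-en-1-one (enol form of 2-nitrocyclopentane-1,3-dione) | O=C1CCC(O)=C1[N+](=O)[O-] | intermediate
12 | 2-amino-3-hydroxycyclopent-2-en-1-one hydrochloride | NC1=C(O)CCC1=O.Cl | intermediate
13 | potassium (1E,3E)-5-oxopenta-1,3-dien-1-olate (glutaconaldehyde potassium salt) | [K+].[O-]/C=C/C=C/C=O | starting material
14 | (2E,4E)-5-bromopenta-2,4-dienal | Br/C=C/C=C/C=O | intermediate
15 | (2E,4E)-5-bromopenta-2,4-dienoic acid | Br/C=C/C=C/C(=O)O | intermediate
16 | (2E,4E)-5-bromopenta-2,4-dienoyl chloride | Br/C=C/C=C/C(Cl)=O | intermediate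
17 | (2E,4E)-5-bromo-N-(2-hydroxy-5-oxocyclopent-1-en-1-yl)penta-2,4-dienamide | Br/C=C/C=C/C(=O)NC1=C(O)CCC1=O | intermediate
18 | bromobenzene | Brc1ccccc1 | starting material
19 | dioxygen | O=O | starting material
20 | (1S,2S)-3-bromocyclohexa-3,5-diene-1,2-diol | O[C@H]1C=CC=C(Br)[C@H]1O | intermediate
21 | (3aS,7aS)-4-bromo-2,2-dimethyl-3a,7a-dihydro-1,3-benzodioxole | BrC1=CC=C[C@@H]2OC(C)(C)O[C@H]12 | intermediate
22 | (3aR,4R,5S,7aS)-4,7-dibromo-2,2-dimethyl-3a,4,5,7a-tetrahydro-1,3-benzodioxol-5-ol | BrC1=C[C@H](O)[C@@H](Br)[C@@H]2OC(C)(C)O[C@H]12 | intermediate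
23 | (3aR,4S,7aS)-4,7-dibromo-2,2-dimethyl-3a,7a-dihydro-1,3-benzodioxol-5(4H)-one | BrC1=CC(=O)[C@@H](Br)[C@@H]2OC(C)(C)O[C@H]12 | intermediate
24 | (4S,5R,6S)-3,6-dibromo-4,5-dihydroxycyclohex-2-en-1-one | BrC1=CC(=O)[C@@H](Br)[C@H](O)[C@@H]1O | intermediate
25 | (1R,5S,6R)-4-bromo-5-hydroxy-7-oxabicyclo[4.1.0]hept-3-en-2-one | BrC1=CC(=O)[C@@H]2O[C@@H]2[C@@H]1O | intermediate
26 | (1R,5S,6S)-4-bromo-5-[(trimethylsilyl)oxy]-7-oxabicyclo[4.1.0]hept-3-en-2-one | BrC1=CC(=O)[C@@H]2O[C@@H]2[C@@H]1O[Si](C)(C)C | intermediate
27 | (triisopropylsilyl)acetylene | C#C[Si](C(C)C)(C(C)C)C(C)C | starting material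
28 | (1R,2R,5S,6S)-4-bromo-2-[(triisopropylsilyl)ethynyl]-5-[(trimethylsilyl)oxy]-7-oxabicyclo[4.1.0]hept-3-en-2-ol | BrC1=C[C@@](O)(C#C[Si](C(C)C)(C(C)C)C(C)C)[C@@H]2O[C@@H]2[C@@H]1O[Si](C)(C)C | intermediate
29 | (1R,2R,5S,6R)-4-bromo-2-[(triisopropylsilyl)ethynyl]-7-oxabicyclo[4.1.0]hept-3-ene-2,5-diol | BrC1=C[C@@](O)(C#C[Si](C(C)C)(C(C)C)C(C)C)[C@@H]2O[C@@H]2[C@@H]1O | intermediate
30 | (1S,5R,6R)-3-bromo-5-hydroxy-5-[(triisopropylsilyl)ethynyl]-7-oxabicyclo[4.1.0]hept-3-en-2-one | BrC1=C[C@@](O)(C#C[Si](C(C)C)(C(C)C)C(C)C)[C@@H]2O[C@@H]2C1=O | intermediate
31 | (2E,4R)-N-[(1S,5R,6R)-5-hydroxy-2-oxo-5-[(triisopropylsilyl)ethynyl]-7-oxabicyclo[4.1.0]hept-3-en-3-yl]-2,4-dimethyloct-2-enamide | CCCC[C@@H](C)/C=C(\C)C(=O)NC1=C[C@@](O)(C#C[Si](C(C)C)(C(C)C)C(C)C)[C@@H]2O[C@@H]2C1=O | intermediate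
32 | (2E,4R)-N-[(1S,5R,6R)-5-ethynyl-5-hydroxy-2-oxo-7-oxabicyclo[4.1.0]hept-3-en-3-yl]-2,4-dimethyloct-2-enamide | CCCC[C@@H](C)/C=C(\C)C(=O)NC1=C[C@@](O)(C#C)[C@@H]2O[C@@H]2C1=O | intermediate
33 | (2E,4R)-N-[(1S,5R,6R)-5-hydroxy-2-oxo-5-[(E)-2-(tributylstannyl)ethenyl]-7-oxabicyclo[4.1.0]hept-3-en-3-yl]-2,4-dimethyloct-2-enamide | CCCC[C@@H](C)/C=C(\C)C(=O)NC1=C[C@@](O)(/C=C/[Sn](CCCC)(CCCC)CCCC)[C@@H]2O[C@@H]2C1=O | intermediate
34 | (2E,4R)-N-[(1S,5S,6R)-5-hydroxy-5-[(1E,3E,5E)-7-[(2-hydroxy-5-oxocyclopent-1-en-1-yl)amino]-7-oxohepta-1,3,5-trien-1-yl]-2-oxo-7-oxabicyclo[4.1.0]hept-3-en-3-yl]-2,4-dimethyloct-2-enamide (CNP0259711.1) | CCCC[C@@H](C)/C=C(\C)C(=O)NC1=C[C@@](O)(/C=C/C=C/C=C/C(=O)NC2=C(O)CCC2=O)[C@@H]2O[C@@H]2C1=O | target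

## Step count and least certain steps

Total step count: 22. Longest linear sequence: 12 steps (steps 11–22, from 18 to 34); the two side branches take 5 steps each (steps 1–5 and 6–10).

Step 11 (key step). The most likely failure is an insufficient supply of 20. Substrate toxicity and volatility can stall the whole-cell oxidation, and the diol can lose water and rearomatise during concentration. Fallback, reagent-controlled and without fermentation: setting out from 27, its lithium acetylide would be added to commercial 4,4-dimethoxycyclohexa-2,5-dien-1-one to give 4,4-dimethoxy-1-[(triisopropylsilyl)ethynyl]cyclohexa-2,5-dien-1-ol F1. Aqueous oxalic acid would hydrolyse the ketal to 4-hydroxy-4-[(triisopropylsilyl)ethynyl]cyclohexa-2,5-dien-1-one F2 (the same structure as A6). Hydroxyl-directed nucleophilic epoxidation (NaN(SiMe3)2, Ph3COOH, the enantiomer of diisopropyl tartrate that leads to the (1S,6R) oxirane, toluene, −50 °C) would give (1S,5R,6R)-5-hydroxy-5-[(triisopropylsilyl)ethynyl]-7-oxabicyclo[4.1.0]hept-3-en-2-one F3 (the same structure as A7). α-Iodination (I2, pyridine, CH2Cl2) would give (1S,5R,6R)-5-hydroxy-3-iodo-5-[(triisopropylsilyl)ethynyl]-7-oxabicyclo[4.1.0]hept-3-en-2-one F4, which would be amidated with 9 under the conditions of step 19, returning to the route at 31.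

Step 13. The most likely failure is loss of regiocontrol in the capture of the bromonium ion (water entering at C5 or in a conjugate sense), or attack on the hindered face; either would put the leaving group in the wrong place. Fallback from 21: epoxidation (mCPBA, CH2Cl2, 0 °C) of the unbrominated alkene anti to the dioxolane would give the oxirane F5. Hydroxide opening at the allylic carbon (aq. KOH, DMSO, 80 °C) would give the trans-diol F6. MnO2 in CH2Cl2 would oxidise only the allylic C4 hydroxyl to the hydroxy ketone F7, and MsCl/Et3N would give the C5 mesylate F8. The conditions of step 15 would then remove the acetal to the diol mesylate F9 and close the oxirane from the C6 oxygen, returning at 25.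

Step 15. The most likely failure is β-elimination across C5–C6 from the acidic α-bromo ketone followed by aromatisation, acid-promoted dehydration during acetal cleavage, or epimerisation at C5 that leaves the bromide cis to the C6 oxygen. Fallback from 20, which replaces the acid-labile acetal by fluoride-labile ethers so that unmasking and closure happen together without an acidic stage: TBSOTf/2,6-lutidine would give the bis(tert-butyldimethylsilyl) ether F10. NBS in aqueous THF would give the bromohydrin F11, and Dess–Martin periodinane the ketone F12. Bu4NF buffered with AcOH in THF at 0 °C would release the C6 alkoxide, which should close at once, returning at 25.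

Step 19. The most likely failure is base-mediated degradation of the epoxy ketone (fragmentation or aromatisation to an aminophenol), or conjugate addition of the diamine ligand outrunning C–N coupling. Fallback from 29, which couples before the ketone exists: 29 and 9 with CuI, MeNHCH2CH2NHMe and K2CO3 in toluene at 90 °C would give the enamide diol (2E,4R)-N-[(1R,2R,5R,6R)-2,5-dihydroxy-5-[(triisopropylsilyl)ethynyl]-7-oxabicyclo[4.1.0]hept-3-en-3-yl]-2,4-dimethyloct-2-enamide F13 (configuration as in the SMILES). Dess–Martin oxidation of its secondary hydroxyl would return at 31.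

Step 21. The most likely failure is competing reduction of the enone or reductive opening of the epoxy ketone by the palladium hydride/tin hydride system, partial formation of the internal stannane, and protodestannylation on purification. Fallback from 32, which avoids tin hydride: platinum-catalysed hydrosilylation (PtCl2, XPhos, BnMe2SiH, THF, rt), known to place silicon on the terminal carbon of propargylic alcohols with E geometry, would give the benzyldimethylsilyl alkene F14. Fluoride-promoted Hiyama–Denmark coupling with 17 (Pd2(dba)3, Bu4NF, THF, rt) would return at 34.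

## Further compounds

F1 | step 11 | 4,4-dimethoxy-1-[(triisopropylsilyl)ethynyl]cyclohexa-2,5-dien-1-ol | COC1(OC)C=CC(O)(C#C[Si](C(C)C)(C(C)C)C(C)C)C=C1
F2 | step 11 | 4-hydroxy-4-[(triisopropylsilyl)ethynyl]cyclohexa-2,5-dien-1-one | O=C1C=CC(O)(C#C[Si](C(C)C)(C(C)C)C(C)C)C=C1
F3 | step 11 | (1S,5R,6R)-5-hydroxy-5-[(triisopropylsilyl)ethynyl]-7-oxabicyclo[4.1.0]hept-3-en-2-one | C1=C[C@@](O)(C#C[Si](C(C)C)(C(C)C)C(C)C)[C@@H]2O[C@@H]2C1=O
F4 | step 11 | (1S,5R,6R)-5-hydroxy-3-iodo-5-[(triisopropylsilyl)ethynyl]-7-oxabicyclo[4.1.0]hept-3-en-2-one | IC1=C[C@@](O)(C#C[Si](C(C)C)(C(C)C)C(C)C)[C@@H]2O[C@@H]2C1=O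
F5 | step 13 | oxirane of 21 on the unbrominated alkene, anti to the dioxolane | BrC1=C[C@H]2O[C@H]2[C@@H]3OC(C)(C)O[C@H]13
F6 | step 13 | trans-diol analogue of 22 (hydroxyl in place of the sp3 bromine) | BrC1=C[C@H](O)[C@@H](O)[C@@H]2OC(C)(C)O[C@H]12
F7 | step 13 | hydroxy ketone analogue of 23 (hydroxyl in place of the sp3 bromine) | BrC1=CC(=O)[C@@H](O)[C@@H]2OC(C)(C)O[C@H]12
F8 | step 13 | methanesulfonate of F7 | BrC1=CC(=O)[C@@H](OS(C)(=O)=O)[C@@H]2OC(C)(C)O[C@H]12
F9 | step 13 | diol mesylate analogue of 24 (mesyloxy in place of the sp3 bromine) | BrC1=CC(=O)[C@@H](OS(C)(=O)=O)[C@H](O)[C@@H]1O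
F10 | step 15 | bis(tert-butyldimethylsilyl) ether of 20 | BrC1=CC=C[C@H](O[Si](C)(C)C(C)(C)C)[C@@H]1O[Si](C)(C)C(C)(C)C
F11 | step 15 | bis(tert-butyldimethylsilyl) analogue of 22 | BrC1=C[C@H](O)[C@@H](Br)[C@H](O[Si](C)(C)C(C)(C)C)[C@@H]1O[Si](C)(C)C(C)(C)C
F12 | step 15 | bis(tert-butyldimethylsilyl) analogue of 23 | BrC1=CC(=O)[C@@H](Br)[C@H](O[Si](C)(C)C(C)(C)C)[C@@H]1O[Si](C)(C)C(C)(C)C
F13 | step 19 | (2E,4R)-N-[(1R,2R,5R,6R)-2,5-dihydroxy-5-[(triisopropylsilyl)ethynyl]-7-oxabicyclo[4.1.0]hept-3-en-3-yl]-2,4-dimethyloct-2-enamide | CCCC[C@@H](C)/C=C(\C)C(=O)NC1=C[C@@](O)(C#C[Si](C(C)C)(C(C)C)C(C)C)[C@@H]2O[C@@H]2[C@@H]1O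
F14 | step 21 | benzyldimethylsilyl analogue of 33 ((E)-2-[benzyl(dimethyl)silyl]ethenyl in place of the stannylethenyl group) | CCCC[C@@H](C)/C=C(\C)C(=O)NC1=C[C@@](O)(/C=C/[Si](C)(C)Cc3ccccc3)[C@@H]2O[C@@H]2C1=O
A1 | alternative 1 | tert-butyl(dimethyl){[(1S)-4-[(triisopropylsilyl)ethynyl]cyclohexa-2,4-dien-1-yl]oxy}silane | CC(C)(C)[Si](C)(C)O[C@H]1CC=C(C#C[Si](C(C)C)(C(C)C)C(C)C)C=C1
A2 | alternative 1 | endoperoxide of A1 (2,3-dioxabicyclo[2.2.2]oct-5-ene, peroxide bridge anti to the silyloxy group) | CC(C)(C)[Si](C)(C)O[C@H]1C[C@@H]2OO[C@H]1C=C2C#C[Si](C(C)C)(C(C)C)C(C)C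
A3 | alternative 1 | syn C3–C4, C5–C6 bis-epoxide with C1 silyl ether | C1[C@@H]3O[C@]3(C#C[Si](C(C)C)(C(C)C)C(C)C)[C@@H]2O[C@@H]2[C@H]1O[Si](C)(C)C(C)(C)C
A4 | alternative 2 | cyclohepta-3,6-diene-1,2,5-trione (para-tropoquinone) | O=C1C=CC(=O)C(=O)C=C1
A5 | alternative 2 | methyl 1-hydroxy-4-oxocyclohexa-2,5-diene-1-carboxylate | COC(=O)C1(O)C=CC(=O)C=C1
A6 | alternative 3 | 4-hydroxy-4-[(triisopropylsilyl)ethynyl]cyclohexa-2,5-dien-1-one | O=C1C=CC(O)(C#C[Si](C(C)C)(C(C)C)C(C)C)C=C1
A7 | alternative 3 | (1S,5R,6R)-5-hydroxy-5-[(triisopropylsilyl)ethynyl]-7-oxabicyclo[4.1.0]hept-3-en-2-one | C1=C[C@@](O)(C#C[Si](C(C)C)(C(C)C)C(C)C)[C@@H]2O[C@@H]2C1=O
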